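The earlier runs and the new flask were generated by integration with made-up constants, noise included.

A small charge of substrate, 0.065 M in the oak run, and a larger one, 0.098 M in the maple run, both with gas held and the same free catalyst, are what I reckon this flask from.

common to all: gas 29 mM (held); free catalyst 0.91 mM
- oak: substrate 0.065 M; run made earlier
- maple: substrate 0.098 M; run made earlier
- flask: substrate 0.13 M; time 12 min

| run | time / min | substrate / % | catalyst intermediate D / % | target / % | catalyst intermediate C / % | isomer of the product / % | catalyst intermediate B / % |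
|---|---|---|---|---|---|---|---|
| oak | 1.00 | 76.9 | 0.9 | 16.3 | 0 | 6.7 | 0 |
| oak | 2.00 | 55.4 | 0 | 25.7 | 0.9 | 16.0 | 0 |
| oak | 2.50 | 46.8 | 0 | 29.0 | 1.4 | 24.7 | 1.7 |
| oak | 4.00 | 27.0 | 2.0 | 33.2 | 0 | 37.7 | 0 |
| oak | 6.00 | 9.0 | 0 | 36.1 | 1.0 | 54.6 | 0 |
| oak | 10.0 | 0 | 0 | 35.5 | 0.8 | 65.2 | 0 |
| oak | 15.0 | 0.3 | 0 | 34.8 | 0 | 65.2 | 0 |
| maple | 1.00 | 82.9 | 0 | 12.5 | 0.2 | 3.4 | 0 |
| maple | 2.00 | 66.7 | 0 | 20.5 | 1.1 | 13.3 | 0.5 |
| maple | 2.50 | 59.7 | 0.4 | 22.2 | 0.5 | 18.1 | 0 |
| maple | 4.00 | 43.0 | 0.2 | 26.5 | 0 | 31.3 | 0.9 |
| maple | 6.00 | 20.7 | 0.9 | 32.0 | 0.8 | 45.3 | 0 |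
| maple | 10.0 | 4.3 | 0 | 34.7 | 0 | 62.6 | 0 |
| maple | 15.0 | 0 | 0 | 32.7 | 0 | 65.3 | 0 |

(scatter of a reading: 1 percentage point)

- the analysis behind the earlier runs scatters by 1 percentage point, standard deviation
- at the start none of the gas is in solution

* where most of what was charged as substrate, at 12 min is found (catalyst intermediate B / isomer of the product / catalyst intermediate D / target / substrate / catalyst intermediate C)
* the largest share itself, whichever of these holds it, in percent of the substrate charged

I start with the rate of substrate loss over the first 1.00 min: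

oak: 15.0 mM min⁻¹; maple: r = 16.8 mM min⁻¹

The charge grew by a factor 1.51 but the rate by 1.12, so the start is close to zero order in substrate, and I take r for the flask.

Then it slows, in two ways. From 2.00 min the maple run has about as much substrate as oak was charged with, yet up to 4.00 min it runs at 11.6 mM min⁻¹, a factor 0.773 on oak's start, so something besides substrate is slowing it. From 6.00 min to 10.0 min, with substrate read down from 20.7% to 4.3%, the maple run falls to 4.02 mM min⁻¹, a further factor 0.347. Accumulated, the mean rate m of the maple run over its first 10.0 min is: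

m = 9.38 mM min⁻¹, or 0.558 of r

Held for 12 min in the flask, m turns over 86.6% of the charge. The larger charge of the flask should reach low substrate later, so I take this as my low estimate and the whole charge as my high one.

In oak's last reading what was turned over stands as target and isomer of the product, and an even split, 0.5, is the zero of my scale. That reading gives 65.2% for s, the isomer's share of what has been turned over, above even.

isomer share: from s × 86.6% = 56.5% to s = 65.2%; I commit to the middle, 60.8%

The forecast gives isomer of the product at 60%, in its words “Isomer takes the remainder”.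

The flask gives isomer of the product at 61.2%, with 4.29% substrate left.

    gas ⇌ reagent, rate k1*(csat - [reagent]) (kL = 0.0598 s⁻¹)
    target ⇌ isomer of the product (K = 1.94, k = 0.0115 s⁻¹)
    reagent + free catalyst → catalyst intermediate A (k = 539 L mol⁻¹ s⁻¹)
    substrate + catalyst intermediate A ⇌ catalyst intermediate B (K = 19.8 L mol⁻¹, k = 22.5 L mol⁻¹ s⁻¹)
    catalyst intermediate D → free catalyst + target (k = 2.04 s⁻¹)
    catalyst intermediate C ⇌ catalyst intermediate D (K = 1.10, k = 0.608 s⁻¹)
    catalyst intermediate B ⇌ by-product + catalyst intermediate C (K = 0.260 M, k = 71.1 s⁻¹)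

In the flask the relaxation half-life of target and isomer of the product, 0.663 min by that step alone, is short against the 12 min of the run, and s times the 95.7% turned over gives 62.4%. In a neighbour flask with 0.0036 M of free catalyst and 0% substrate left at the same time, s gives 65.2%, and that neighbour holds 66.0% isomer of the product.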